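**Retrosynthetic overview**
- Andavadoic acid 18 ← methyl ester 16 ← C3–CH2 bond made by adding silyl ketene acetal 14 to the peroxycarbenium ion from methoxydioxolane 13.
- The 1,2-dioxolane (the only ring, closed in step 4) ← (E)-enone 10 + H2O2: the C5–O bond forms by enantioselective conjugate addition (sets C5), and the C3–O bond by hemiketalisation.
- Enone 10 ← (E)-enoate 8 ← syn-carbocupration of ethyl but-2-ynoate 4 with the copper reagent from bromide 3 ← PhMgBr 1 + 1,10-dibromodecane 2.

The facial sense in step 4 is set by a cinchona amine catalyst, used as whichever of the two pseudo-enantiomers gives the 5S series.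

**Step 1**
Reactants: 1 phenylmagnesium bromide (PhMgBr); 2 1,10-dibromodecane
Product: 3 (10-bromodecyl)benzene
Conditions: 2 (3 equiv), Li2CuCl4 (3 mol%), THF, −10 °C → rt, slow addition of 1; excess 2 recovered by distillation
Reagents that add atoms: none
Why: Kochi-type copper-catalysed Grignard/primary alkyl bromide cross-coupling, where the threefold excess of dibromide suppresses double arylation; no stereocentre is formed.

**Step 2**
Reactants: 3 (10-bromodecyl)benzene; 4 ethyl but-2-ynoate
Product: 8 ethyl (E)-3-methyl-13-phenyltridec-2-enoate, via Grignard reagent 5 (not isolated), via alkylcopper reagent 6 (not isolated), via alkenylcopper adduct 7 (not isolated)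
Conditions: Mg turnings, THF, rt → 40 °C; CuBr·SMe2 (1.0 equiv), −40 °C; 4 (0.9 equiv), −78 °C, 2 h; aq NH4Cl at −78 °C
Reagents that add atoms: none
Why: Grignard formation, transmetalation to the organocopper and syn-carbocupration (conjugate addition) of the ynoate, then protonation of the alkenylcopper with retention at −78 °C, put the chain trans to the ester and fix the E geometry.

**Step 3**
Reactants: 8 ethyl (E)-3-methyl-13-phenyltridec-2-enoate
Product: 10 (E)-4-methyl-14-phenyltetradec-3-en-2-one, via Weinreb amide 9 (not isolated)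
Conditions: MeNHOMe·HCl (1.6 equiv), i-PrMgCl (3.2 equiv), THF, −20 °C; then MeMgBr (3 equiv), 0 °C; cold aq HCl quench
Reagents that add atoms: methylmagnesium bromide, C[Mg]Br
Why: One-pot Weinreb ketone synthesis (ester aminolysis by MeN(OMe)MgCl, then Grignard addition), where the chelated tetrahedral adduct prevents over-addition and the alkene geometry is untouched.

**Step 4**
Reactants: 10 (E)-4-methyl-14-phenyltetradec-3-en-2-one
Product: 12 (5S)-3,5-dimethyl-5-(10-phenyldecyl)-1,2-dioxolan-3-ol (mixture of C3 anomers), via hydroperoxy ketone 11 (not isolated)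
Conditions: 9-amino-9-deoxy-epi-quinine or 9-amino-9-deoxy-epi-quinidine (10 mol%, whichever delivers (S)-11), Cl3CCO2H (20 mol%), 50% aq H2O2 (3 equiv), 1,4-dioxane (1 M), 32 °C, 48 h
Reagents that add atoms: hydrogen peroxide, OO
Why: Proposed new method: primary-amine iminium catalysis is extended to an acyclic β,β-disubstituted enone so that H2O2 adds to a fully substituted β-carbon and creates a tetrasubstituted C–OO stereocentre; the cinchona amine condenses with the methyl ketone to the (E)-alkene iminium ion (the small cis-β methyl is tolerated as the cis-β ring carbon is in 3-alkylcyclohexenones), the protonated quinuclidine and the trichloroacetate hold H2O2 by hydrogen bonds and deliver it to one face of C4, and after enamine hydrolysis the OOH of 11 adds 5-exo to the ketone to give hemiketal 12, which removes the adduct from the retro-Michael and epoxide channels, so fixed E geometry plus single-face delivery sets C5 as S; the closest known reaction type is the same amine-salt-catalysed asymmetric hydroperoxidation of β-monosubstituted acyclic enones to peroxyhemiketals and epoxidation of 3-alkylcyclohexenones, together with the racemic H2O2 addition to mesityl oxide that gives the analogous 3-hydroxy-1,2-dioxolane.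

**Step 5**
Reactants: 12 (5S)-3,5-dimethyl-5-(10-phenyldecyl)-1,2-dioxolan-3-ol
Product: 13 (5S)-3-methoxy-3,5-dimethyl-5-(10-phenyldecyl)-1,2-dioxolane (mixture at C3)
Conditions: MeOH, p-TsOH·H2O (5 mol%), rt, 2 h
Reagents that add atoms: methanol, CO
Why: Acid-catalysed exchange of the peroxyhemiketal hydroxyl for methoxy (ketalisation through the peroxycarbenium ion) leaves C5 untouched, and the C3 mixture is of no consequence because C3 is ionised in the next step.

**Step 6**
Reactants: 13 (5S)-3-methoxy-3,5-dimethyl-5-(10-phenyldecyl)-1,2-dioxolane; 14 tert-butyl[(1-methoxyethenyl)oxy]dimethylsilane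
Product: 16 methyl 2-[(3R,5S)-3,5-dimethyl-5-(10-phenyldecyl)-1,2-dioxolan-3-yl]acetate, via peroxycarbenium ion 15 (not isolated)
Conditions: 14 (2.5 equiv), TMSOTf (0.3 equiv), CH2Cl2, −78 → −40 °C; chromatography removes the minor C3 epimer
Reagents that add atoms: none
Why: Mukaiyama-type addition of a silyl ketene acetal to the Lewis-acid-generated peroxycarbenium ion, in which inside attack on the envelope with the long chain pseudo-equatorial places CH2CO2Me trans to the chain (3R); selectivity is expected to be modest (about 2–3:1) and the isomers are separated.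

**Step 7**
Reactants: 16 methyl 2-[(3R,5S)-3,5-dimethyl-5-(10-phenyldecyl)-1,2-dioxolan-3-yl]acetate
Product: 18 andavadoic acid (2-[(3R,5S)-3,5-dimethyl-5-(10-phenyldecyl)-1,2-dioxolan-3-yl]acetic acid), via lithium carboxylate 17 (not isolated)
Conditions: LiOH·H2O (3 equiv), THF/H2O 3:1, 0 °C → rt; 1 M HCl to pH 3
Reagents that add atoms: lithium hydroxide, [Li+].[OH-]
Why: Ester saponification, tolerated because both peroxide carbons are fully substituted (no Kornblum–DeLaMare pathway), so neither stereocentre is touched.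

**Compound list**
1 | phenylmagnesium bromide | Br[Mg]c1ccccc1 | starting material
2 | 1,10-dibromodecane | BrCCCCCCCCCCBr | starting material
3 | (10-bromodecyl)benzene | BrCCCCCCCCCCc1ccccc1 | intermediate
4 | ethyl but-2-ynoate | CCOC(=O)C#CC | starting material
5 | 10-phenyldecylmagnesium bromide | Br[Mg]CCCCCCCCCCc1ccccc1 | intermediate
6 | 10-phenyldecylcopper (as its MgBr2 complex) | [Cu]CCCCCCCCCCc1ccccc1 | intermediate
7 | ethyl (Z)-2-cuprio-3-methyl-13-phenyltridec-2-enoate | CCOC(=O)/C([Cu])=C(\C)CCCCCCCCCCc1ccccc1 | intermediate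
8 | ethyl (E)-3-methyl-13-phenyltridec-2-enoate | CCOC(=O)/C=C(\C)CCCCCCCCCCc1ccccc1 | intermediate
9 | (E)-N-methoxy-N,3-dimethyl-13-phenyltridec-2-enamide | CON(C)C(=O)/C=C(\C)CCCCCCCCCCc1ccccc1 | intermediate
10 | (E)-4-methyl-14-phenyltetradec-3-en-2-one | CC(=O)/C=C(\C)CCCCCCCCCCc1ccccc1 | intermediate
11 | (S)-4-hydroperoxy-4-methyl-14-phenyltetradecan-2-one | CC(=O)C[C@](C)(CCCCCCCCCCc1ccccc1)OO | intermediate
12 | (5S)-3,5-dimethyl-5-(10-phenyldecyl)-1,2-dioxolan-3-ol | C[C@]1(CCCCCCCCCCc2ccccc2)CC(C)(O)OO1 | intermediate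
13 | (5S)-3-methoxy-3,5-dimethyl-5-(10-phenyldecyl)-1,2-dioxolane | C[C@]1(CCCCCCCCCCc2ccccc2)CC(C)(OC)OO1 | intermediate
14 | tert-butyl[(1-methoxyethenyl)oxy]dimethylsilane | C=C(OC)O[Si](C)(C)C(C)(C)C | starting material
15 | (5S)-3,5-dimethyl-5-(10-phenyldecyl)-1,2-dioxolan-3-ylium cation (peroxycarbenium ion) | C[C@]1(CCCCCCCCCCc2ccccc2)CC(C)=[O+]O1 | intermediate
16 | methyl 2-[(3R,5S)-3,5-dimethyl-5-(10-phenyldecyl)-1,2-dioxolan-3-yl]acetate | C[C@]1(CCCCCCCCCCc2ccccc2)C[C@](C)(CC(=O)OC)OO1 | intermediate
17 | lithium 2-[(3R,5S)-3,5-dimethyl-5-(10-phenyldecyl)-1,2-dioxolan-3-yl]acetate | C[C@]1(CCCCCCCCCCc2ccccc2)C[C@](C)(CC(=O)[O-])OO1.[Li+] | intermediate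
18 | andavadoic acid, 2-[(3R,5S)-3,5-dimethyl-5-(10-phenyldecyl)-1,2-dioxolan-3-yl]acetic acid | C[C@]1(CCCCCCCCCCc2ccccc2)C[C@](C)(CC(=O)O)OO1 | target

**Totals**
Total step count: 7. Longest linear sequence: 7 (from 1 and 2 to 18).

**Steps most likely to fail and their fallbacks**

Step 3 (one-pot ester to methyl ketone). The hindered β,β-disubstituted enoate may aminolyse incompletely. The fallback sets out from 8: saponification (LiOH, THF/MeOH/H2O, 50 °C) gives (E)-3-methyl-13-phenyltridec-2-enoic acid F1. MeLi (2.2 equiv, Et2O, 0 °C, inverse quench into cold aq HCl) then gives the methyl ketone through the dilithium gem-diolate and comes back to the route at 10.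

Step 4 (the proposed new hydroperoxidation). Risks are slow iminium formation at the hindered ketone, E/Z scrambling through the dienamine that would erode ee, and competing closure to the epoxy ketone. The fallback uses known chemistry and sets out from 10.
- Corey–Bakshi–Shibata reduction ((R)-2-methyl-CBS-oxazaborolidine, BH3·SMe2, THF, −20 °C) gives (2S,3E)-4-methyl-14-phenyltetradec-3-en-2-ol F2.
- mCPBA (CH2Cl2, 0 °C), hydroxyl-directed and threo-selective through A1,3 strain from the cis methyl group, gives (1S)-1-[(2R,3R)-3-methyl-3-(10-phenyldecyl)oxiran-2-yl]ethan-1-ol F3.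
- NaAlH2(OCH2CH2OMe)2 (THF, 0 °C) delivers hydride to the epoxide carbon next to the carbinol and gives (2S,4R)-4-methyl-14-phenyltetradecane-2,4-diol F4.
- TsCl/pyridine sulfonylates only the secondary hydroxyl and gives (2S,4R)-4-hydroxy-4-methyl-14-phenyltetradecan-2-yl 4-methylbenzenesulfonate F5.
- KOt-Bu (THF, 0 °C → rt) closes (2R,4R)-2,4-dimethyl-2-(10-phenyldecyl)oxetane F6.
- Ethereal H2O2 with catalytic TMSOTf (Et2O, −78 → 0 °C) opens the oxetane at the tertiary carbon with inversion and gives (2R,4S)-4-hydroperoxy-4-methyl-14-phenyltetradecan-2-ol F7.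
- Dess–Martin periodinane (NaHCO3, CH2Cl2, 0 °C) oxidises the secondary alcohol to 11, which closes to the hemiketal, and the fallback comes back to the route at 12.

Step 6 (peroxycarbenium alkylation). Risks are low diastereoselectivity at C3, sluggish reaction of the ketene acetal at the tertiary cation, and Lewis-acid-induced O–O fragmentation. The fallback sets out from 13.
- Hosomi–Sakurai-type allylation (allyltrimethylsilane, TMSOTf, CH2Cl2, −78 °C) gives (3S,5S)-3,5-dimethyl-5-(10-phenyldecyl)-3-(prop-2-en-1-yl)-1,2-dioxolane F8, with its C3 epimer removed by chromatography.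
- Ozonolysis (O3, CH2Cl2/MeOH, −78 °C; Me2S) gives 2-[(3R,5S)-3,5-dimethyl-5-(10-phenyldecyl)-1,2-dioxolan-3-yl]acetaldehyde F9.
- Pinnick oxidation (NaClO2, NaH2PO4, 2-methylbut-2-ene, t-BuOH/H2O) gives the acid and comes back to the route at 18, bypassing 16 and step 7.

**Further compounds**
F1 | step 3 | (E)-3-methyl-13-phenyltridec-2-enoic acid | OC(=O)/C=C(\C)CCCCCCCCCCc1ccccc1
F2 | step 4 | (2S,3E)-4-methyl-14-phenyltetradec-3-en-2-ol | C[C@H](O)/C=C(\C)CCCCCCCCCCc1ccccc1
F3 | step 4 | (1S)-1-[(2R,3R)-3-methyl-3-(10-phenyldecyl)oxiran-2-yl]ethan-1-ol | C[C@H](O)[C@H]1O[C@]1(C)CCCCCCCCCCc1ccccc1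
F4 | step 4 | (2S,4R)-4-methyl-14-phenyltetradecane-2,4-diol | C[C@H](O)C[C@](C)(O)CCCCCCCCCCc1ccccc1
F5 | step 4 | (2S,4R)-4-hydroxy-4-methyl-14-phenyltetradecan-2-yl 4-methylbenzenesulfonate | C[C@H](OS(=O)(=O)c1ccc(C)cc1)C[C@](C)(O)CCCCCCCCCCc1ccccc1
F6 | step 4 | (2R,4R)-2,4-dimethyl-2-(10-phenyldecyl)oxetane | C[C@@H]1C[C@@](C)(CCCCCCCCCCc2ccccc2)O1
F7 | step 4 | (2R,4S)-4-hydroperoxy-4-methyl-14-phenyltetradecan-2-ol | C[C@@H](O)C[C@](C)(CCCCCCCCCCc1ccccc1)OO
F8 | step 6 | (3S,5S)-3,5-dimethyl-5-(10-phenyldecyl)-3-(prop-2-en-1-yl)-1,2-dioxolane | C[C@]1(CCCCCCCCCCc2ccccc2)C[C@](C)(CC=C)OO1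
F9 | step 6 | 2-[(3R,5S)-3,5-dimethyl-5-(10-phenyldecyl)-1,2-dioxolan-3-yl]acetaldehyde | C[C@]1(CCCCCCCCCCc2ccccc2)C[C@](C)(CC=O)OO1
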